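**Plan**

- Retrosynthetic cuts: the ester and the exocyclic C=CH2 go back to a silyl-protected alcohol and a C1 ketone. The bond from the quaternary ring carbon C2 to the side-chain CH2 is cut (enolate plus primary iodide). The C2 methyl goes back to an α-methylene ketone. Ring B is cut across C2–C3 and C4–C4a, and the dioxane across its two C–O bonds.
- Enabling feature: ring B (C1, C2, C3, C4, C4a, C8a) carries an sp2 carbon, C1, next to the ring-fusion carbon C8a. With C1 as an enol ether, C2=C1–C8a=C4a (the last bond lying in ring A) is a 2-alkoxy diene. The C3(Me)–C4 unit is an (E)-crotonyl dienophile whose acyl group at C4 is excised afterwards.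
- Forward order: ring A from 4-methylanisole; ring B by [4+2] onto ring A; C2 methyl and C1–C2 silyl enol ether by 1,4-hydrosilylation of the α-methylene ketone; C2 quaternary centre by alkylation of the derived lithium enolate with the preformed dioxane iodide; methylenation; ester.
- Ring stereochemistry: C3 and C4a from an endo Diels–Alder reaction under control of an (R)-oxazolidinone auxiliary; C8a by kinetic protonation (cis fusion); C2 by alkylation anti to the C3 methyl.
- Side-chain stereochemistry: the quaternary peroxide carbon from (R)-linalool through an oxetane that H2O2 opens with inversion; the CH–O and CH–CH3 centres from reagent-controlled syn-hydroboration of an (E)-alkene, then SN2 ring closure with inversion.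

Key step: step 5

Locants for the bicyclic part: C1 (ring carbon of the exocyclic C=CH2, a ketone or enol ether earlier), C2 (quaternary), C3 (CHMe), C4 (CH2), C4a and C8a (ring fusion), C5 (=CH), C6 (=C–Me), C7, C8.
Assumption: the numbered starting materials are bought, (R)-linalool in high enantiomeric purity; anhydrous ethereal H2O2 is handled behind a shield.

**Route**

Step 1
Reactants: 1 4-methylanisole
Product: 3 4-methylcyclohex-3-en-1-one, via Birch diene 2 (not isolated)
Conditions: Li, NH3(l)/THF, t-BuOH, −78 to −33 °C; then (CO2H)2, MeOH/H2O, 23 °C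
Reagents that add atoms: water, O
Why: Birch reduction leaves both substituents on sp2 carbons, and mild hydrolysis of the enol ether should stop at the β,γ-unsaturated ketone.

Step 2
Reactants: 3 4-methylcyclohex-3-en-1-one
Product: 5 4-methylcyclohexa-1,3-dien-1-yl trifluoromethanesulfonate, via lithium dienolate 4 (not isolated)
Conditions: LiN(i-Pr)2, THF, −78 °C; PhNTf2, −78 to 0 °C
Reagents that add atoms: N-phenylbis(trifluoromethanesulfonimide), O=S(=O)(N(c1ccccc1)S(=O)(=O)C(F)(F)F)C(F)(F)F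
Why: The α-CH2 that is also allylic is the most acidic site, so enolisation should give the conjugated dienolate, which is O-sulfonylated (enol triflate formation).

Step 3
Reactants: 5 4-methylcyclohexa-1,3-dien-1-yl trifluoromethanesulfonate; 6 tributyl(1-ethoxyethenyl)stannane
Product: 7 1-(1-ethoxyethenyl)-4-methylcyclohexa-1,3-diene
Conditions: Pd(PPh3)4 (5 mol %), LiCl, THF, 65 °C
Reagents that add atoms: none
Why: Stille coupling of an alkenyl triflate with an α-alkoxyvinylstannane should deliver the 2-ethoxy triene directly.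

Step 4
Reactants: 8 (R)-4-benzyl-1,3-oxazolidin-2-one; 9 (E)-but-2-enoyl chloride
Product: 11 (R)-4-benzyl-3-[(E)-but-2-enoyl]-1,3-oxazolidin-2-one, via N-lithio oxazolidinone 10 (not isolated)
Conditions: n-BuLi, THF, −78 °C; then 9, −78 to 0 °C
Reagents that add atoms: none
Why: N-acylation of the lithiated auxiliary is a standard way to make N-enoyl oxazolidinones.

Step 5
Reactants: 7 1-(1-ethoxyethenyl)-4-methylcyclohexa-1,3-diene; 11 (R)-4-benzyl-3-[(E)-but-2-enoyl]-1,3-oxazolidin-2-one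
Product: 12 (4R)-4-benzyl-3-{[(1S,2R,8aS)-4-ethoxy-2,7-dimethyl-1,2,3,5,6,8a-hexahydronaphthalen-1-yl]carbonyl}-1,3-oxazolidin-2-one
Conditions: Et2AlCl (1.4 equiv), CH2Cl2, −78 to −40 °C; quench with aq. NaHCO3/KNaC4H4O6
Reagents that add atoms: none
Why: Et2AlCl chelates both imide carbonyls of 11 and locks the s-cis enoyl unit, which should undergo an asynchronous, endo-selective [4+2] cycloaddition with the 2-ethoxy diene of 7 (Lewis-acid Diels–Alder reaction of an N-enoyl oxazolidinone), the enol-ether CH2 bonding to the crotonyl β-carbon (C2–C3) and the ring CH to the α-carbon (C4–C4a). Ring B closes as a six-membered ring in one intermolecular (4+2) event, formally a 6-endo closure if the second bond lags behind the first. The C3 methyl and the C4 acyl group keep the (E) relation of the dienophile, C4a follows from the endo transition state, and the absolute sense comes from the benzyl group of the (R)-auxiliary, which blocks one face of the chelated dienophile. Regiochemistry follows from the largest HOMO coefficient at the CH2 terminus next to the OEt-bearing carbon, so OEt and acyl end up 1,4 on ring B. Site selectivity is needed against the ring diene of 7, whose two termini are fully substituted and should react far more slowly. The C1=C8a enol ether that remains stores the future ketone and leaves C8a unset until protonation.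

Step 6
Reactants: 12 (the cycloadduct)
Product: 15 (1S,2R,4aS,8aR)-2,7-dimethyl-4-oxo-1,2,3,4,4a,5,6,8a-octahydronaphthalene-1-carboxylic acid, via lithium peroxycarboxylate 13 (not isolated), via lithium carboxylate 14 (not isolated)
Conditions: LiOH, 30% H2O2, THF/H2O, 0 °C; Na2SO3 (aq); then 1 M HCl to pH 2, 23 °C
Reagents that add atoms: hydrogen peroxide, OO; water, O
Why: Hydroperoxide cleaves the exocyclic imide carbonyl (standard auxiliary removal), and acid hydrolysis of the enol ether should protonate C8a from the face away from C5 and the C4 carboxyl, giving the cis-fused ketone under kinetic control.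

Step 7
Reactants: 15 (the keto acid)
Product: 17 (3S,4aR,8aS)-3,6-dimethyl-3,4,4a,7,8,8a-hexahydronaphthalen-1(2H)-one, via thiohydroxamate ester 16 (not isolated)
Conditions: N-hydroxypyridine-2-thione, DCC, DMAP (cat.), CH2Cl2, 0 to 23 °C, dark; then t-BuSH, PhH, hν (W lamp), 80 °C
Reagents that add atoms: none
Why: Barton reductive decarboxylation removes the activating acyl group; the secondary C4 radical takes hydrogen from the thiol and C4 becomes a plain CH2.

Step 8
Reactants: 17 (the cis-fused ketone)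
Product: 21 (3S,4aR,8aS)-3,6-dimethyl-2-methylidene-3,4,4a,7,8,8a-hexahydronaphthalen-1(2H)-one, via lithium enolate 18 (not isolated), via Mannich base 19 (not isolated), via methiodide 20 (not isolated)
Conditions: LiN(i-Pr)2, THF, −78 °C; Me2N=CH2 iodide, −78 to 23 °C; MeI, MeOH; then aq. NaHCO3/CH2Cl2
Reagents that add atoms: dimethyl(methylidene)ammonium iodide, C[N+](C)=C.[I-]
Why: Kinetic deprotonation should take the C2 methylene in preference to the ring-fusion methine C8a, and Mannich alkylation, quaternisation and E1cB loss of NMe3 (Eschenmoser methylenation) give the α-methylene ketone.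

Step 9
Reactants: 21 (the α-methylene ketone, used freshly prepared)
Product: 22 dimethyl(phenyl){[(3S,4aR,8aS)-2,3,6-trimethyl-3,4,4a,7,8,8a-hexahydronaphthalen-1-yl]oxy}silane
Conditions: PhMe2SiH (1.2 equiv), RhCl(PPh3)3 (1 mol %), PhH, 50 °C
Reagents that add atoms: dimethyl(phenyl)silane, C[SiH](C)c1ccccc1
Why: Rhodium-catalysed 1,4-hydrosilylation of an s-cis enone with a monohydrosilane should deliver hydride to the exocyclic CH2 and silicon to oxygen, so =CH2 becomes the C2 methyl and the C1=C2 silyl enol ether forms regiospecifically without any free enolate; the trisubstituted alkene of ring A is too hindered to react.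

Step 10
Reactants: 23 (R)-linalool
Product: 24 (2E,6R)-2,6-dimethylocta-2,7-diene-1,6-diol
Conditions: SeO2 (0.3 equiv), t-BuOOH, salicylic acid (cat.), CH2Cl2, 23 °C
Reagents that add atoms: tert-butyl hydroperoxide, CC(C)(C)OO
Why: SeO2 allylic oxidation (ene reaction, then 2,3-sigmatropic shift) should hydroxylate the (E)-methyl of the trisubstituted alkene and leave the vinyl group alone.

Step 11
Reactants: 24 (the diol)
Product: 25 (3R,6E)-8-{[tert-butyl(diphenyl)silyl]oxy}-3,7-dimethylocta-1,6-dien-3-ol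
Conditions: t-BuPh2SiCl, imidazole, CH2Cl2, 0 °C
Reagents that add atoms: tert-butyl(chloro)diphenylsilane, CC(C)(C)[Si](Cl)(c1ccccc1)c1ccccc1
Why: Silylation takes the primary allylic alcohol; the tertiary alcohol is too hindered to react.

Step 12
Reactants: 25 (the silyl ether)
Product: 27 (3R,6E)-8-{[tert-butyl(diphenyl)silyl]oxy}-3,7-dimethyloct-6-ene-1,3-diol, via alkylborane 26 (not isolated)
Conditions: 9-BBN (1.3 equiv), THF, 0 to 23 °C; then NaOH (aq), 30% H2O2
Reagents that add atoms: hydrogen peroxide, OO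
Why: Anti-Markovnikov hydroboration–oxidation; 9-BBN should take the monosubstituted alkene and spare the trisubstituted one.

Step 13
Reactants: 27 (the 1,3-diol)
Product: 29 tert-butyl({(2E)-2-methyl-5-[(2R)-2-methyloxetan-2-yl]pent-2-en-1-yl}oxy)diphenylsilane, via monotosylate 28 (not isolated)
Conditions: n-BuLi (1.0 equiv), THF, 0 °C; TsCl (1.0 equiv); then n-BuLi (1.05 equiv), 0 to 60 °C
Reagents that add atoms: none
Why: Sulfonylation of the primary alkoxide followed by 4-exo-tet Williamson closure by the tertiary alkoxide (oxetane synthesis from a 1,3-diol) keeps the C–O bond of the stereocentre intact.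

Step 14
Reactants: 29 (the oxetane alkene)
Product: 31 (2R,3S)-1-{[tert-butyl(diphenyl)silyl]oxy}-2-methyl-5-[(2R)-2-methyloxetan-2-yl]pentan-3-ol, via dialkylborane 30 (not isolated)
Conditions: IpcBH2 made from (+)-α-pinene (1.5 equiv), Et2O, −25 °C; then NaOH (aq), 30% H2O2
Reagents that add atoms: hydrogen peroxide, OO
Why: Asymmetric hydroboration–oxidation: boron adds to the less substituted carbon and hydrogen to the methyl-bearing carbon on the same face of the (E)-alkene, which fixes the anti relation of OH and CH3, and the isopinocampheyl group selects the face (the antipode that turns 2-methylbut-2-ene into (S)-3-methylbutan-2-ol); a minor diastereomer should be separable.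

Step 15
Reactants: 31 (the oxetane alcohol)
Product: 32 (2R,3S)-1-{[tert-butyl(diphenyl)silyl]oxy}-2-methyl-5-[(2R)-2-methyloxetan-2-yl]pentan-3-yl methanesulfonate
Conditions: MeSO2Cl, Et3N, CH2Cl2, 0 °C
Reagents that add atoms: methanesulfonyl chloride, CS(=O)(=O)Cl
Why: O-sulfonylation of the secondary alcohol with retention prepares the later SN2 closure.

Step 16
Reactants: 32 (the mesylate)
Product: 33 (2R,3S,6S)-1-{[tert-butyl(diphenyl)silyl]oxy}-6-hydroperoxy-8-hydroxy-2,6-dimethyloctan-3-yl methanesulfonate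
Conditions: anhydrous H2O2 in Et2O (10 equiv), Me3SiOTf (0.5 equiv), Et2O, −78 to 0 °C
Reagents that add atoms: hydrogen peroxide, OO
Why: Lewis-acid-activated opening of the oxetane by H2O2 at the tertiary carbon (SN2-like, inversion) is a known stereospecific route to 3-hydroperoxy alkanols and sets the quaternary peroxide carbon.

Step 17
Reactants: 33 (the hydroperoxy mesylate)
Product: 34 2-[(3S,6R)-6-[(2R)-1-{[tert-butyl(diphenyl)silyl]oxy}propan-2-yl]-3-methyl-1,2-dioxan-3-yl]ethan-1-ol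
Conditions: KOt-Bu (1.1 equiv), 18-crown-6, THF, 0 °C
Reagents that add atoms: none
Why: Intramolecular SN2 alkylation of the hydroperoxide anion (6-exo-tet) on the secondary mesylate should close the 1,2-dioxane with inversion at the CH–O carbon; the less acidic primary alcohol stays protonated.

Step 18
Reactants: 34 (the dioxane alcohol)
Product: 35 tert-butyl{(2R)-2-[(3R,6S)-6-(2-iodoethyl)-6-methyl-1,2-dioxan-3-yl]propoxy}diphenylsilane
Conditions: PPh3, I2, imidazole (premixed), CH2Cl2, 0 °C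
Reagents that add atoms: iodine, II
Why: Appel-type iodination of the primary alcohol; premixing leaves no free phosphine to attack the peroxide.

Step 19
Reactants: 22 (the silyl enol ether); 35 (the iodide)
Product: 37 (2R,3S,4aR,8aS)-2-(2-{(3R,6R)-6-[(2R)-1-{[tert-butyl(diphenyl)silyl]oxy}propan-2-yl]-3-methyl-1,2-dioxan-3-yl}ethyl)-2,3,6-trimethyl-3,4,4a,7,8,8a-hexahydronaphthalen-1(2H)-one, via lithium enolate 36 (not isolated)
Conditions: MeLi (1.0 equiv), THF, 0 to 23 °C; then 35, HMPA, −78 to 0 °C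
Reagents that add atoms: none
Why: MeLi attacks silicon and releases the regiodefined, salt-free lithium enolate, which is C-alkylated by the primary iodide once the MeLi is consumed (enolate alkylation); the electrophile should enter anti to the neighbouring C3 methyl, which sits pseudoaxial to avoid allylic strain with the C2 methyl, so the two methyls end up cis.

Step 20
Reactants: 37 (the ketone)
Product: 38 tert-butyl{(2R)-2-[(3R,6R)-6-methyl-6-{2-[(2R,3S,4aR,8aS)-2,3,6-trimethyl-1-methylidene-1,2,3,4,4a,7,8,8a-octahydronaphthalen-2-yl]ethyl}-1,2-dioxan-3-yl]propoxy}diphenylsilane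
Conditions: Cp2TiMe2 (3 equiv), toluene, 65 °C, dark
Reagents that add atoms: dimethyltitanocene, C[Ti](C)(C1C=CC=C1)C1C=CC=C1
Why: Carbonyl methylenation by the titanium methylidene formed thermally from Cp2TiMe2 (Petasis olefination) is non-basic, so C8a should not epimerise, and the dialkyl peroxide and silyl ether are expected to survive.

Step 21
Reactants: 38 (the silyl ether)
Product: 39 (2R)-2-[(3R,6R)-6-methyl-6-{2-[(2R,3S,4aR,8aS)-2,3,6-trimethyl-1-methylidene-1,2,3,4,4a,7,8,8a-octahydronaphthalen-2-yl]ethyl}-1,2-dioxan-3-yl]propan-1-ol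
Conditions: Bu4NF, AcOH, THF, 23 °C
Reagents that add atoms: none
Why: Buffered fluoride desilylation frees the primary alcohol without base-induced peroxide fragmentation.

Step 22
Reactants: 39 (the primary alcohol)
Product: 40 (2S)-2-[(3R,6R)-6-methyl-6-{2-[(2R,3S,4aR,8aS)-2,3,6-trimethyl-1-methylidene-1,2,3,4,4a,7,8,8a-octahydronaphthalen-2-yl]ethyl}-1,2-dioxan-3-yl]propanoic acid
Conditions: TEMPO (0.2 equiv), PhI(OAc)2 (2.5 equiv), MeCN/pH 7 buffer, 23 °C
Reagents that add atoms: water, O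
Why: Nitroxyl-catalysed oxidation through the aldehyde hydrate to the acid runs near neutral pH and should spare both alkenes, the peroxide and the α-stereocentre.

Step 23
Reactants: 40 (the acid)
Product: 41 methyl (2S)-2-[(3R,6R)-6-methyl-6-{2-[(2R,3S,4aR,8aS)-2,3,6-trimethyl-1-methylidene-1,2,3,4,4a,7,8,8a-octahydronaphthalen-2-yl]ethyl}-1,2-dioxan-3-yl]propanoate
Conditions: Me3SiCHN2, toluene/MeOH, 0 °C
Reagents that add atoms: (trimethylsilyl)diazomethane, C[Si](C)(C)C=[N+]=[N-]
Why: Esterification with a diazoalkane is neutral and should leave the peroxide and the α-stereocentre untouched.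

**Compound list**

1 | 4-methylanisole | COc1ccc(C)cc1 | starting material
2 | 1-methoxy-4-methylcyclohexa-1,4-diene | COC1=CCC(C)=CC1 | intermediate
3 | 4-methylcyclohex-3-en-1-one | CC1=CCC(=O)CC1 | intermediate
4 | lithium 4-methylcyclohexa-1,3-dien-1-olate | [Li+].[O-]C1=CC=C(C)CC1 | intermediate
5 | 4-methylcyclohexa-1,3-dien-1-yl trifluoromethanesulfonate | CC1=CC=C(OS(=O)(=O)C(F)(F)F)CC1 | intermediate
6 | tributyl(1-ethoxyethenyl)stannane | CCCC[Sn](CCCC)(CCCC)C(=C)OCC | starting material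
7 | 1-(1-ethoxyethenyl)-4-methylcyclohexa-1,3-diene | CCOC(=C)C1=CC=C(C)CC1 | intermediate
8 | (R)-4-benzyl-1,3-oxazolidin-2-one | O=C1N[C@H](Cc2ccccc2)CO1 | starting material
9 | (E)-but-2-enoyl chloride | C/C=C/C(Cl)=O | starting material
10 | lithium salt of (R)-4-benzyl-1,3-oxazolidin-2-one | [Li+].O=C1[N-][C@H](Cc2ccccc2)CO1 | intermediate
11 | (R)-4-benzyl-3-[(E)-but-2-enoyl]-1,3-oxazolidin-2-one | C/C=C/C(=O)N1[C@H](Cc2ccccc2)COC1=O | intermediate
12 | (4R)-4-benzyl-3-{[(1S,2R,8aS)-4-ethoxy-2,7-dimethyl-1,2,3,5,6,8a-hexahydronaphthalen-1-yl]carbonyl}-1,3-oxazolidin-2-one | CCOC1=C2CCC(C)=C[C@H]2[C@@H](C(=O)N3[C@H](Cc4ccccc4)COC3=O)[C@H](C)C1 | intermediate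
13 | lithium (1S,2R,8aS)-4-ethoxy-2,7-dimethyl-1,2,3,5,6,8a-hexahydronaphthalene-1-carboperoxoate | [Li+].CCOC1=C2CCC(C)=C[C@H]2[C@@H](C(=O)O[O-])[C@H](C)C1 | intermediate
14 | lithium (1S,2R,8aS)-4-ethoxy-2,7-dimethyl-1,2,3,5,6,8a-hexahydronaphthalene-1-carboxylate | [Li+].CCOC1=C2CCC(C)=C[C@H]2[C@@H](C([O-])=O)[C@H](C)C1 | intermediate
15 | (1S,2R,4aS,8aR)-2,7-dimethyl-4-oxo-1,2,3,4,4a,5,6,8a-octahydronaphthalene-1-carboxylic acid | O=C1[C@H]2CCC(C)=C[C@H]2[C@@H](C(=O)O)[C@H](C)C1 | intermediate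
16 | 2-thioxopyridin-1(2H)-yl ester of acid 15 | O=C1[C@H]2CCC(C)=C[C@H]2[C@@H](C(=O)ON3C=CC=CC3=S)[C@H](C)C1 | intermediate
17 | (3S,4aR,8aS)-3,6-dimethyl-3,4,4a,7,8,8a-hexahydronaphthalen-1(2H)-one (cis-fused) | O=C1[C@H]2CCC(C)=C[C@H]2C[C@H](C)C1 | intermediate
18 | lithium (3S,4aR,8aS)-3,6-dimethyl-3,4,4a,7,8,8a-hexahydronaphthalen-1-olate | [Li+].[O-]C1=C[C@@H](C)C[C@@H]2C=C(C)CC[C@H]12 | intermediate
19 | (3S,4aR,8aS)-2-[(dimethylamino)methyl]-3,6-dimethyl-3,4,4a,7,8,8a-hexahydronaphthalen-1(2H)-one (C2 epimers) | O=C1[C@H]2CCC(C)=C[C@H]2C[C@H](C)C1CN(C)C | intermediate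
20 | trimethylammonium iodide of 19 | O=C1[C@H]2CCC(C)=C[C@H]2C[C@H](C)C1C[N+](C)(C)C.[I-] | intermediate
21 | (3S,4aR,8aS)-3,6-dimethyl-2-methylidene-3,4,4a,7,8,8a-hexahydronaphthalen-1(2H)-one | O=C1[C@H]2CCC(C)=C[C@H]2C[C@H](C)C1=C | intermediate
22 | dimethyl(phenyl){[(3S,4aR,8aS)-2,3,6-trimethyl-3,4,4a,7,8,8a-hexahydronaphthalen-1-yl]oxy}silane | C[Si](C)(c1ccccc1)OC1=C(C)[C@@H](C)C[C@@H]2C=C(C)CC[C@H]12 | intermediate
23 | (R)-linalool, (3R)-3,7-dimethylocta-1,6-dien-3-ol | C=C[C@](C)(O)CCC=C(C)C | starting material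
24 | (2E,6R)-2,6-dimethylocta-2,7-diene-1,6-diol | C=C[C@](C)(O)CC/C=C(\C)CO | intermediate
25 | (3R,6E)-8-{[tert-butyl(diphenyl)silyl]oxy}-3,7-dimethylocta-1,6-dien-3-ol | C=C[C@](C)(O)CC/C=C(\C)CO[Si](c1ccccc1)(c1ccccc1)C(C)(C)C | intermediate
26 | B-alkyl-9-borabicyclo[3.3.1]nonane from 25 (boron on the terminal carbon) | C1CC2CCCC(C1)B2CC[C@](C)(O)CC/C=C(\C)CO[Si](c1ccccc1)(c1ccccc1)C(C)(C)C | intermediate
27 | (3R,6E)-8-{[tert-butyl(diphenyl)silyl]oxy}-3,7-dimethyloct-6-ene-1,3-diol | OCC[C@](C)(O)CC/C=C(\C)CO[Si](c1ccccc1)(c1ccccc1)C(C)(C)C | intermediate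
28 | primary 4-methylbenzenesulfonate of diol 27 | Cc1ccc(cc1)S(=O)(=O)OCC[C@](C)(O)CC/C=C(\C)CO[Si](c1ccccc1)(c1ccccc1)C(C)(C)C | intermediate
29 | tert-butyl({(2E)-2-methyl-5-[(2R)-2-methyloxetan-2-yl]pent-2-en-1-yl}oxy)diphenylsilane | C[C@]1(CCO1)CC/C=C(\C)CO[Si](c1ccccc1)(c1ccccc1)C(C)(C)C | intermediate
30 | isopinocampheyl(alkyl)borane from 29 (boron on the carbinol carbon of 31; isopinocampheyl group from (+)-α-pinene) | C[C@]1(CCO1)CC[C@H](BC1CC2CC(C1C)C2(C)C)[C@H](C)CO[Si](c1ccccc1)(c1ccccc1)C(C)(C)C | intermediate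
31 | (2R,3S)-1-{[tert-butyl(diphenyl)silyl]oxy}-2-methyl-5-[(2R)-2-methyloxetan-2-yl]pentan-3-ol | C[C@]1(CCO1)CC[C@H](O)[C@H](C)CO[Si](c1ccccc1)(c1ccccc1)C(C)(C)C | intermediate
32 | (2R,3S)-1-{[tert-butyl(diphenyl)silyl]oxy}-2-methyl-5-[(2R)-2-methyloxetan-2-yl]pentan-3-yl methanesulfonate | C[C@]1(CCO1)CC[C@H](OS(C)(=O)=O)[C@H](C)CO[Si](c1ccccc1)(c1ccccc1)C(C)(C)C | intermediate
33 | (2R,3S,6S)-1-{[tert-butyl(diphenyl)silyl]oxy}-6-hydroperoxy-8-hydroxy-2,6-dimethyloctan-3-yl methanesulfonate | OCC[C@@](C)(OO)CC[C@H](OS(C)(=O)=O)[C@H](C)CO[Si](c1ccccc1)(c1ccccc1)C(C)(C)C | intermediate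
34 | 2-[(3S,6R)-6-[(2R)-1-{[tert-butyl(diphenyl)silyl]oxy}propan-2-yl]-3-methyl-1,2-dioxan-3-yl]ethan-1-ol | OCC[C@]1(C)CC[C@H]([C@H](C)CO[Si](c2ccccc2)(c2ccccc2)C(C)(C)C)OO1 | intermediate
35 | tert-butyl{(2R)-2-[(3R,6S)-6-(2-iodoethyl)-6-methyl-1,2-dioxan-3-yl]propoxy}diphenylsilane | ICC[C@]1(C)CC[C@H]([C@H](C)CO[Si](c2ccccc2)(c2ccccc2)C(C)(C)C)OO1 | intermediate
36 | lithium (3S,4aR,8aS)-2,3,6-trimethyl-3,4,4a,7,8,8a-hexahydronaphthalen-1-olate | [Li+].[O-]C1=C(C)[C@@H](C)C[C@@H]2C=C(C)CC[C@H]12 | intermediate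
37 | (2R,3S,4aR,8aS)-2-(2-{(3R,6R)-6-[(2R)-1-{[tert-butyl(diphenyl)silyl]oxy}propan-2-yl]-3-methyl-1,2-dioxan-3-yl}ethyl)-2,3,6-trimethyl-3,4,4a,7,8,8a-hexahydronaphthalen-1(2H)-one | O=C1[C@H]2CCC(C)=C[C@H]2C[C@H](C)[C@@]1(C)CC[C@]1(C)CC[C@H]([C@H](C)CO[Si](c2ccccc2)(c2ccccc2)C(C)(C)C)OO1 | intermediate
38 | tert-butyl{(2R)-2-[(3R,6R)-6-methyl-6-{2-[(2R,3S,4aR,8aS)-2,3,6-trimethyl-1-methylidene-1,2,3,4,4a,7,8,8a-octahydronaphthalen-2-yl]ethyl}-1,2-dioxan-3-yl]propoxy}diphenylsilane | C=C1[C@H]2CCC(C)=C[C@H]2C[C@H](C)[C@@]1(C)CC[C@]1(C)CC[C@H]([C@H](C)CO[Si](c2ccccc2)(c2ccccc2)C(C)(C)C)OO1 | intermediate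
39 | (2R)-2-[(3R,6R)-6-methyl-6-{2-[(2R,3S,4aR,8aS)-2,3,6-trimethyl-1-methylidene-1,2,3,4,4a,7,8,8a-octahydronaphthalen-2-yl]ethyl}-1,2-dioxan-3-yl]propan-1-ol | C=C1[C@H]2CCC(C)=C[C@H]2C[C@H](C)[C@@]1(C)CC[C@]1(C)CC[C@H]([C@H](C)CO)OO1 | intermediate
40 | (2S)-2-[(3R,6R)-6-methyl-6-{2-[(2R,3S,4aR,8aS)-2,3,6-trimethyl-1-methylidene-1,2,3,4,4a,7,8,8a-octahydronaphthalen-2-yl]ethyl}-1,2-dioxan-3-yl]propanoic acid | C=C1[C@H]2CCC(C)=C[C@H]2C[C@H](C)[C@@]1(C)CC[C@]1(C)CC[C@H]([C@H](C)C(=O)O)OO1 | intermediate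
41 | methyl (2S)-2-[(3R,6R)-6-methyl-6-{2-[(2R,3S,4aR,8aS)-2,3,6-trimethyl-1-methylidene-1,2,3,4,4a,7,8,8a-octahydronaphthalen-2-yl]ethyl}-1,2-dioxan-3-yl]propanoate | C=C1[C@H]2CCC(C)=C[C@H]2C[C@H](C)[C@@]1(C)CC[C@]1(C)CC[C@H]([C@H](C)C(=O)OC)OO1 | target

**Step count and risks**

Total step count: 23. Longest linear sequence: 14 steps (steps 10 to 23, from (R)-linalool); the ring branch (steps 1 to 3, 5 to 9, 19 to 23) is 13 steps.

The three steps most likely to fail:

Step 5. The electron-rich triene may ionise or oligomerise under the aluminium Lewis acid, the dienophile may add across the ring diene, or endo and facial control may be incomplete. The fallback replaces the Lewis-acid cycloaddition by an anionic annulation. It sets out from 7, which is hydrolysed with wet oxalic acid to 1-(4-methylcyclohexa-1,3-dien-1-yl)ethan-1-one F1. Kinetic deprotonation with LiN(i-Pr)2 at −78 °C gives the cross-conjugated lithium dienolate F2. Addition of 11 should then give, by Michael addition at the crotonyl β-carbon and ring-closing Michael addition of the imide enolate onto the dienone, the keto imide (4R)-4-benzyl-3-{[(1S,2R,4aS,8aR)-2,7-dimethyl-4-oxo-1,2,3,4,4a,5,6,8a-octahydronaphthalen-1-yl]carbonyl}-1,3-oxazolidin-2-one F3. Cleavage with LiOH/H2O2 brings the route back at 15.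

Step 14. Facial selection by the monoalkylborane on an acyclic trisubstituted alkene may be modest, and the borane may open the oxetane. The fallback builds the two centres by crotylboration and sets out from 23. 9-BBN hydroboration–oxidation gives (3R)-3,7-dimethyloct-6-ene-1,3-diol F4, and n-BuLi/TsCl/n-BuLi closes it to (2R)-2-methyl-2-(4-methylpent-3-en-1-yl)oxetane F5. Ozonolysis (O3, then Me2S) gives 3-[(2R)-2-methyloxetan-2-yl]propanal F6. The (E)-crotyldiisopinocampheylborane antipode that delivers the anti adduct gives (3S,4R)-4-methyl-1-[(2R)-2-methyloxetan-2-yl]hex-5-en-3-ol F7. Ozonolysis with NaBH4 work-up gives (2R,3S)-2-methyl-5-[(2R)-2-methyloxetan-2-yl]pentane-1,3-diol F8, and silylation of the primary hydroxyl with t-BuPh2SiCl returns to the route at 31.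

Step 20. Methylenation of a ketone flanked by a quaternary carbon may be slow, the titanium species may cleave the O–O bond, and C8a may epimerise on prolonged heating. The fallback sets out from 37 and replaces carbonyl olefination by cross-coupling. KN(SiMe3)2 and PhNTf2 give the enol triflate (C1=C8a) F9. Coupling with Me3SiCH2MgCl under Pd(PPh3)4 gives the allylsilane F10. Protodesilylation with CF3CO2H (SE2′, proton delivered to C8a from the less hindered face) should give the exocyclic alkene and reset the cis ring fusion, coming back at 38.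

**Further compounds**

F1 | step 5 | 1-(4-methylcyclohexa-1,3-dien-1-yl)ethan-1-one | CC(=O)C1=CC=C(C)CC1
F2 | step 5 | lithium 1-(4-methylcyclohexa-1,3-dien-1-yl)ethen-1-olate | [Li+].[O-]C(=C)C1=CC=C(C)CC1
F3 | step 5 | (4R)-4-benzyl-3-{[(1S,2R,4aS,8aR)-2,7-dimethyl-4-oxo-1,2,3,4,4a,5,6,8a-octahydronaphthalen-1-yl]carbonyl}-1,3-oxazolidin-2-one | O=C1[C@H]2CCC(C)=C[C@H]2[C@@H](C(=O)N3[C@H](Cc4ccccc4)COC3=O)[C@H](C)C1
F4 | step 14 | (3R)-3,7-dimethyloct-6-ene-1,3-diol | OCC[C@](C)(O)CCC=C(C)C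
F5 | step 14 | (2R)-2-methyl-2-(4-methylpent-3-en-1-yl)oxetane | C[C@]1(CCO1)CCC=C(C)C
F6 | step 14 | 3-[(2R)-2-methyloxetan-2-yl]propanal | C[C@]1(CCO1)CCC=O
F7 | step 14 | (3S,4R)-4-methyl-1-[(2R)-2-methyloxetan-2-yl]hex-5-en-3-ol | C[C@]1(CCO1)CC[C@H](O)[C@H](C)C=C
F8 | step 14 | (2R,3S)-2-methyl-5-[(2R)-2-methyloxetan-2-yl]pentane-1,3-diol | C[C@]1(CCO1)CC[C@H](O)[C@H](C)CO
F9 | step 20 | enol trifluoromethanesulfonate of ketone 37 (C1=C8a) | FC(F)(F)S(=O)(=O)OC1=C2CCC(C)=C[C@H]2C[C@H](C)[C@@]1(C)CC[C@]1(C)CC[C@H]([C@H](C)CO[Si](c2ccccc2)(c2ccccc2)C(C)(C)C)OO1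
F10 | step 20 | 1-[(trimethylsilyl)methyl] C1=C8a alkene from F9 | C[Si](C)(C)CC1=C2CCC(C)=C[C@H]2C[C@H](C)[C@@]1(C)CC[C@]1(C)CC[C@H]([C@H](C)CO[Si](c2ccccc2)(c2ccccc2)C(C)(C)C)OO1
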